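Target 19 is a (2S,4R)-flavan (rings A and C, ring B = 4-hydroxyphenyl; plain locants) bonded through C4 to C8' of (2S)-pinocembrin (rings D and F; primed locants).
Retrosynthetic cuts, last bond first: three O-benzyl groups; ring F at C4'–C4a' (Friedel–Crafts acylation) and O1'–C2' (Mitsunobu ether); ring C at O1–C2 (cyclodehydration) and C2–ring B (Grignard); finally C4–C4a and O1–C2 of a 4-arylchroman-2-ol.
Enabling feature: C4 is a diarylmethine on C4a of ring A, which is a 3,5-dimethoxyphenol unit nucleophilic at the carbon ortho to its hydroxyl, while C2–C3–C4 are the three carbons of an enal carrying ring D.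
Forward order: ring D enal (3 steps), ring C closed as a lactol by formal [3+3] annulation, reopened with the ring B Grignard reagent and reclosed as the 2,4-trans flavan, ring F annulated on the unmasked ring D phenol, hydrogenolysis.
Stereochemistry: C4 from the (S)-diarylprolinol silyl ether catalyst, C2 by thermodynamic relay from C4, C2' from ethyl (R)-3-hydroxy-3-phenylpropanoate by Mitsunobu inversion.

Key step: step 4

Remark: the CIP descriptor at flavan C4 switches between S and R along the route only because the ranking of rings A and D changes with their substituents; the spatial arrangement set in step 4 is never altered.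

Step 1
Reactants: 1 2,4,6-trihydroxybenzaldehyde
Product: 2 2,4-bis(benzyloxy)-6-hydroxybenzaldehyde
Conditions: BnBr (2.1 equiv), K2CO3, DMF, 0 °C to rt
Reagents that add atoms: benzyl bromide, BrCc1ccccc1
Why: Williamson etherification should stop at the dibenzyl stage because the 4-hydroxyl and one 2-hydroxyl are alkylated readily, whereas the last ortho hydroxyl is hydrogen-bonded to the formyl group and is the least nucleophilic.

Step 2
Reactants: 2 2,4-bis(benzyloxy)-6-hydroxybenzaldehyde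
Product: 3 2-(allyloxy)-4,6-bis(benzyloxy)benzaldehyde
Conditions: allyl bromide, K2CO3, DMF, 60 °C
Reagents that add atoms: allyl bromide, C=CCBr
Why: Williamson O-allylation of the chelated phenol under warmer conditions masks the oxygen that later becomes O1' with a group removable by zerovalent palladium in the presence of benzyl ethers.

Step 3
Reactants: 3 2-(allyloxy)-4,6-bis(benzyloxy)benzaldehyde
Product: 4 (E)-3-[2-(allyloxy)-4,6-bis(benzyloxy)phenyl]prop-2-enal
Conditions: Ph3P=CHCHO (1.3 equiv), toluene, 90 °C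
Reagents that add atoms: (triphenylphosphoranylidene)acetaldehyde, O=CC=P(c1ccccc1)(c1ccccc1)c1ccccc1
Why: Wittig olefination with the stabilised formylmethylene ylide is (E)-selective, and a small excess of ylide with monitoring should hold the two-carbon homologation at the enal stage.

Step 4
Reactants: 4 (E)-3-[2-(allyloxy)-4,6-bis(benzyloxy)phenyl]prop-2-enal; 5 3,5-dimethoxyphenol
Product: 8 (4S)-4-[2-(allyloxy)-4,6-bis(benzyloxy)phenyl]-5,7-dimethoxychroman-2-ol (both C2 anomers), via iminium benzoate 6 (not isolated), via open-chain hydroxy aldehyde 7 (not isolated)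
Conditions: (S)-2-[diphenyl(trimethylsilyloxy)methyl]pyrrolidine (20 mol %), PhCO2H (20 mol %), toluene (concentrated), rt to 40 °C, prolonged
Reagents that add atoms: none
Why: The pyrrolidine condenses with enal 4 to the (E)-s-trans iminium ion 6, the ring carbon of 5 lying between OH and OMe adds to its β-carbon, and rearomatisation followed by hydrolysis of the catalyst-bound adduct releases hydroxy aldehyde 7, whose phenol oxygen then adds to the formyl group. The closest known reaction type is the organocatalytic enantioselective Friedel–Crafts alkylation and hemiacetalisation of electron-rich phenols and naphthols with enals to give 4-arylchroman-2-ols. Ring C is thus assembled by an intermolecular C4–C4a bond formation followed by 6-exo-trig closure of O1 onto C2, a formal [3+3] annulation. The C4 stereocentre is controlled by the catalyst: its (S)-configured diphenyl(silyloxy)methyl group covers one face of 6, so the arene should enter from the open face and give (4S)-8, which is the target arrangement, while the anomeric C2 is inconsequential. The step needs 1,4- over 1,2-addition and ortho over para C-alkylation of the phenol; the first follows from iminium activation, the second from hydrogen bonding of the phenol hydroxyl to the iminium carboxylate pair and from the fact that only the ortho adduct can be trapped as a lactol. The two ortho alkoxy groups twist ring D out of conjugation, which limits its deactivating donation but hinders the β-carbon, hence the acid co-catalyst, high concentration and long reaction time.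

Step 5
Reactants: 8 (4S)-4-[2-(allyloxy)-4,6-bis(benzyloxy)phenyl]-5,7-dimethoxychroman-2-ol; 9 1-(benzyloxy)-4-bromobenzene
Product: 11 (3R)-3-[2-(allyloxy)-4,6-bis(benzyloxy)phenyl]-1-[4-(benzyloxy)phenyl]-3-(2-hydroxy-4,6-dimethoxyphenyl)propan-1-ol (both C1 epimers), via aryl Grignard reagent 10 (not isolated)
Conditions: 9, Mg, THF, 40 °C; then 8 (0.3 equiv relative to 9), THF, 0 °C to rt; aq NH4Cl
Reagents that add atoms: none
Why: The lactol is a masked aldehyde, so one equivalent of Grignard reagent 10 deprotonates and opens it and a second adds to the formyl group (Grignard 1,2-addition); the carbinol configuration is left uncontrolled because that centre is ionised in the next step.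

Step 6
Reactants: 11 (3R)-3-[2-(allyloxy)-4,6-bis(benzyloxy)phenyl]-1-[4-(benzyloxy)phenyl]-3-(2-hydroxy-4,6-dimethoxyphenyl)propan-1-ol
Product: 12 (2S,4S)-4-[2-(allyloxy)-4,6-bis(benzyloxy)phenyl]-2-[4-(benzyloxy)phenyl]-5,7-dimethoxychroman (2,4-trans)
Conditions: p-TsOH·H2O (10 mol %), 4 Å molecular sieves, CH2Cl2, 0 °C to rt
Reagents that add atoms: none
Why: Mild acid ionises the 4-benzyloxybenzylic alcohol to a stabilised cation that the ring A phenol traps (SN1 cyclodehydration, six-membered ring); because this closure is reversible, both carbinol epimers should converge on the 2,4-trans flavan, in which the C2 aryl group is equatorial and the C4 aryl group is held pseudoaxial by peri strain with the 5-methoxy group, so C2 is set (S) by relay from C4.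

Step 7
Reactants: 12 (2S,4S)-4-[2-(allyloxy)-4,6-bis(benzyloxy)phenyl]-2-[4-(benzyloxy)phenyl]-5,7-dimethoxychroman
Product: 13 3,5-bis(benzyloxy)-2-{(2S,4S)-2-[4-(benzyloxy)phenyl]-5,7-dimethoxychroman-4-yl}phenol
Conditions: Pd(PPh3)4 (5 mol %), morpholine, THF, rt
Reagents that add atoms: none
Why: In this Tsuji–Trost deallylation, zerovalent palladium converts the aryl allyl ether into a π-allyl complex that morpholine intercepts, which leaves the benzyl ethers and the benzylic bonds of ring C untouched.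

Step 8
Reactants: 13 3,5-bis(benzyloxy)-2-{(2S,4S)-2-[4-(benzyloxy)phenyl]-5,7-dimethoxychroman-4-yl}phenol; 14 ethyl (R)-3-hydroxy-3-phenylpropanoate
Product: 15 ethyl (3S)-3-(3,5-bis(benzyloxy)-2-{(2S,4R)-2-[4-(benzyloxy)phenyl]-5,7-dimethoxychroman-4-yl}phenoxy)-3-phenylpropanoate
Conditions: PPh3, DIAD, THF, 0 °C to rt
Reagents that add atoms: none
Why: Mitsunobu etherification displaces the oxyphosphonium group of the secondary benzylic alcohol by the phenoxide in an SN2 step, so (R)-14 should give the (S)-aryl ether and with it the configuration of the future C2'.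

Step 9
Reactants: 15 ethyl (3S)-3-(3,5-bis(benzyloxy)-2-{(2S,4R)-2-[4-(benzyloxy)phenyl]-5,7-dimethoxychroman-4-yl}phenoxy)-3-phenylpropanoate
Product: 16 (3S)-3-(3,5-bis(benzyloxy)-2-{(2S,4R)-2-[4-(benzyloxy)phenyl]-5,7-dimethoxychroman-4-yl}phenoxy)-3-phenylpropanoic acid
Conditions: LiOH·H2O, THF/MeOH/H2O, 0 °C to rt; then 1 M HCl to pH 3–4 at 0 °C
Reagents that add atoms: lithium hydroxide, [Li+].[OH-]
Why: Saponification of the ethyl ester at low temperature should outrun E1cB loss of the β-aryloxy group and touches no stereocentre.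

Step 10
Reactants: 16 (3S)-3-(3,5-bis(benzyloxy)-2-{(2S,4R)-2-[4-(benzyloxy)phenyl]-5,7-dimethoxychroman-4-yl}phenoxy)-3-phenylpropanoic acid
Product: 18 (2S)-5,7-bis(benzyloxy)-8-{(2S,4R)-2-[4-(benzyloxy)phenyl]-5,7-dimethoxychroman-4-yl}-2-phenylchroman-4-one, via mixed trifluoroacetic anhydride 17 (not isolated)
Conditions: (CF3CO)2O (1.5 equiv), CH2Cl2, 0 °C
Reagents that add atoms: none
Why: The mixed anhydride acylates the phloroglucinol-type ring D in an intramolecular Friedel–Crafts reaction that can only reach the single free carbon ortho to the tethering oxygen (six-membered ring F), at a temperature where neither the benzylic C–O stereocentres nor the C4 diarylmethine should ionise.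

Step 11
Reactants: 18 (2S)-5,7-bis(benzyloxy)-8-{(2S,4R)-2-[4-(benzyloxy)phenyl]-5,7-dimethoxychroman-4-yl}-2-phenylchroman-4-one
Product: 19 (2S)-5,7-dihydroxy-8-[(2S,4R)-2-(4-hydroxyphenyl)-5,7-dimethoxychroman-4-yl]-2-phenylchroman-4-one
Conditions: H2 (1 atm), 10% Pd/C, EtOAc/MeOH, rt, stopped at full debenzylation
Reagents that add atoms: none
Why: Catalytic hydrogenolysis cleaves the three O-benzyl ethers faster than the cyclic benzylic C–O bonds of rings C and F or the aryl ketone, which is deactivated by its oxygenated ring.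

Compound list
1 | 2,4,6-trihydroxybenzaldehyde | O=Cc1c(O)cc(O)cc1O | starting material
2 | 2,4-bis(benzyloxy)-6-hydroxybenzaldehyde | O=Cc1c(O)cc(OCc2ccccc2)cc1OCc1ccccc1 | intermediate
3 | 2-(allyloxy)-4,6-bis(benzyloxy)benzaldehyde | O=Cc1c(OCC=C)cc(OCc2ccccc2)cc1OCc1ccccc1 | intermediate
4 | (E)-3-[2-(allyloxy)-4,6-bis(benzyloxy)phenyl]prop-2-enal | O=C/C=C/c1c(OCC=C)cc(OCc2ccccc2)cc1OCc1ccccc1 | intermediate
5 | 3,5-dimethoxyphenol | COc1cc(O)cc(OC)c1 | starting material
6 | (S)-1-{(E)-3-[2-(allyloxy)-4,6-bis(benzyloxy)phenyl]prop-2-en-1-ylidene}-2-[diphenyl(trimethylsilyloxy)methyl]pyrrolidin-1-ium benzoate, (E)-iminium | C=CCOc1cc(OCc2ccccc2)cc(OCc2ccccc2)c1/C=C/C=[N+]1\CCC[C@H]1C(c1ccccc1)(c1ccccc1)O[Si](C)(C)C.[O-]C(=O)c1ccccc1 | intermediate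
7 | (3R)-3-[2-(allyloxy)-4,6-bis(benzyloxy)phenyl]-3-(2-hydroxy-4,6-dimethoxyphenyl)propanal | O=CC[C@H](c1c(O)cc(OC)cc1OC)c1c(OCC=C)cc(OCc2ccccc2)cc1OCc1ccccc1 | intermediate
8 | (4S)-4-[2-(allyloxy)-4,6-bis(benzyloxy)phenyl]-5,7-dimethoxychroman-2-ol, both C2 anomers | COc1cc(OC)c2c(c1)OC(O)C[C@H]2c1c(OCC=C)cc(OCc2ccccc2)cc1OCc1ccccc1 | intermediate
9 | 1-(benzyloxy)-4-bromobenzene | Brc1ccc(OCc2ccccc2)cc1 | starting material
10 | 4-(benzyloxy)phenylmagnesium bromide | Br[Mg]c1ccc(OCc2ccccc2)cc1 | intermediate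
11 | (3R)-3-[2-(allyloxy)-4,6-bis(benzyloxy)phenyl]-1-[4-(benzyloxy)phenyl]-3-(2-hydroxy-4,6-dimethoxyphenyl)propan-1-ol, both C1 epimers | OC(C[C@H](c1c(O)cc(OC)cc1OC)c1c(OCC=C)cc(OCc2ccccc2)cc1OCc1ccccc1)c1ccc(OCc2ccccc2)cc1 | intermediate
12 | (2S,4S)-4-[2-(allyloxy)-4,6-bis(benzyloxy)phenyl]-2-[4-(benzyloxy)phenyl]-5,7-dimethoxychroman, 2,4-trans | COc1cc(OC)c2c(c1)O[C@H](c1ccc(OCc3ccccc3)cc1)C[C@H]2c1c(OCC=C)cc(OCc2ccccc2)cc1OCc1ccccc1 | intermediate
13 | 3,5-bis(benzyloxy)-2-{(2S,4S)-2-[4-(benzyloxy)phenyl]-5,7-dimethoxychroman-4-yl}phenol | COc1cc(OC)c2c(c1)O[C@H](c1ccc(OCc3ccccc3)cc1)C[C@H]2c1c(O)cc(OCc2ccccc2)cc1OCc1ccccc1 | intermediate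
14 | ethyl (R)-3-hydroxy-3-phenylpropanoate | CCOC(=O)C[C@@H](O)c1ccccc1 | starting material
15 | ethyl (3S)-3-(3,5-bis(benzyloxy)-2-{(2S,4R)-2-[4-(benzyloxy)phenyl]-5,7-dimethoxychroman-4-yl}phenoxy)-3-phenylpropanoate | COc1cc(OC)c2c(c1)O[C@H](c1ccc(OCc3ccccc3)cc1)C[C@H]2c1c(O[C@@H](CC(=O)OCC)c2ccccc2)cc(OCc2ccccc2)cc1OCc1ccccc1 | intermediate
16 | (3S)-3-(3,5-bis(benzyloxy)-2-{(2S,4R)-2-[4-(benzyloxy)phenyl]-5,7-dimethoxychroman-4-yl}phenoxy)-3-phenylpropanoic acid | COc1cc(OC)c2c(c1)O[C@H](c1ccc(OCc3ccccc3)cc1)C[C@H]2c1c(O[C@@H](CC(=O)O)c2ccccc2)cc(OCc2ccccc2)cc1OCc1ccccc1 | intermediate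
17 | mixed anhydride of acid 16 with trifluoroacetic acid | COc1cc(OC)c2c(c1)O[C@H](c1ccc(OCc3ccccc3)cc1)C[C@H]2c1c(O[C@@H](CC(=O)OC(=O)C(F)(F)F)c2ccccc2)cc(OCc2ccccc2)cc1OCc1ccccc1 | intermediate
18 | (2S)-5,7-bis(benzyloxy)-8-{(2S,4R)-2-[4-(benzyloxy)phenyl]-5,7-dimethoxychroman-4-yl}-2-phenylchroman-4-one | COc1cc(OC)c2c(c1)O[C@H](c1ccc(OCc3ccccc3)cc1)C[C@H]2c1c(OCc2ccccc2)cc(OCc2ccccc2)c2c1O[C@H](c1ccccc1)CC2=O | intermediate
19 | (2S)-5,7-dihydroxy-8-[(2S,4R)-2-(4-hydroxyphenyl)-5,7-dimethoxychroman-4-yl]-2-phenylchroman-4-one | COc1cc(OC)c2c(c1)O[C@H](c1ccc(O)cc1)C[C@H]2c1c(O)cc(O)c2c1O[C@H](c1ccccc1)CC2=O | target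

Total step count: 11. Longest linear sequence: 11 steps (1 to 19); compounds 5, 9 and 14 enter as purchased materials.

Steps most likely to fail

Step 4. The conjugate arylation may stall on the hindered, donor-substituted iminium ion, or a slow, partly reversible addition may erode facial selectivity. The fallback sets out from enal 4 and phenol 5 and returns at lactol 8; it uses cationic instead of iminium activation, for which the electron-rich ring D is an advantage. Enal 4 would be oxidised (NaClO2, NaH2PO4, 2-methyl-2-butene, t-BuOH/H2O; Pinnick oxidation) to (E)-3-[2-(allyloxy)-4,6-bis(benzyloxy)phenyl]acrylic acid F1. With phenol 5 in CF3CO2H/CH2Cl2 at rt, F1 should undergo hydroarylation and lactonisation to racemic 4-[2-(allyloxy)-4,6-bis(benzyloxy)phenyl]-5,7-dimethoxychroman-2-one F2. Preparative chromatography on a chiral stationary phase would deliver the (4S)-lactone F3 and set aside the (4R)-lactone F4. Reduction of F3 with i-Bu2AlH (CH2Cl2, −78 °C) gives lactol 8.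

Step 8. The activated β-hydroxy ester may eliminate to ethyl cinnamate, and ionisation at the benzylic carbon may cause incomplete inversion; both are aggravated by the hindered phenol. The fallback sets out from phenol 13 and returns at acid 16; it uses a coupling partner without an acidic α-hydrogen and unveils the carboxyl group oxidatively. Mitsunobu reaction (PPh3, DIAD, toluene) of 13 with commercial (R)-1-phenylbut-3-en-1-ol (C=CC[C@@H](O)c1ccccc1) should give (2S,4R)-4-{2,4-bis(benzyloxy)-6-[(1S)-1-phenylbut-3-en-1-yloxy]phenyl}-2-[4-(benzyloxy)phenyl]-5,7-dimethoxychroman F5. Lemieux–Johnson cleavage (OsO4 cat., NaIO4, 2,6-lutidine, dioxane/H2O) would give (3S)-3-(3,5-bis(benzyloxy)-2-{(2S,4R)-2-[4-(benzyloxy)phenyl]-5,7-dimethoxychroman-4-yl}phenoxy)-3-phenylpropanal F6. Pinnick oxidation (NaClO2, NaH2PO4, 2-methyl-2-butene) then leads to acid 16, bypassing step 9.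

Step 6. Diastereoselection at C2 may be insufficient, with the 2,4-cis flavan formed alongside, or acid may ionise the C4–ring D bond. The fallback sets out from diol 11 and returns at flavan 12; it sets C2 by reagent control. Oxidation with MnO2 (CH2Cl2) would give (3R)-3-[2-(allyloxy)-4,6-bis(benzyloxy)phenyl]-1-[4-(benzyloxy)phenyl]-3-(2-hydroxy-4,6-dimethoxyphenyl)propan-1-one F7. Corey–Bakshi–Shibata reduction (BH3·SMe2 in excess, (S)-1-methyl-3,3-diphenyltetrahydro-1H,3H-pyrrolo[1,2-c][1,3,2]oxazaborole, THF, −20 °C) should give (1R,3R)-3-[2-(allyloxy)-4,6-bis(benzyloxy)phenyl]-1-[4-(benzyloxy)phenyl]-3-(2-hydroxy-4,6-dimethoxyphenyl)propan-1-ol F8. Intramolecular Mitsunobu etherification (PPh3, DIAD, THF, 0 °C) closes ring C with inversion at the carbinol to give flavan 12 without acid.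

Further compounds
F1 | step 4 | (E)-3-[2-(allyloxy)-4,6-bis(benzyloxy)phenyl]acrylic acid | OC(=O)/C=C/c1c(OCC=C)cc(OCc2ccccc2)cc1OCc1ccccc1
F2 | step 4 | racemic 4-[2-(allyloxy)-4,6-bis(benzyloxy)phenyl]-5,7-dimethoxychroman-2-one | COc1cc(OC)c2c(c1)OC(=O)CC2c1c(OCC=C)cc(OCc2ccccc2)cc1OCc1ccccc1
F3 | step 4 | (4S)-4-[2-(allyloxy)-4,6-bis(benzyloxy)phenyl]-5,7-dimethoxychroman-2-one | COc1cc(OC)c2c(c1)OC(=O)C[C@H]2c1c(OCC=C)cc(OCc2ccccc2)cc1OCc1ccccc1
F4 | step 4 | (4R)-4-[2-(allyloxy)-4,6-bis(benzyloxy)phenyl]-5,7-dimethoxychroman-2-one | COc1cc(OC)c2c(c1)OC(=O)C[C@@H]2c1c(OCC=C)cc(OCc2ccccc2)cc1OCc1ccccc1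
F5 | step 8 | (2S,4R)-4-{2,4-bis(benzyloxy)-6-[(1S)-1-phenylbut-3-en-1-yloxy]phenyl}-2-[4-(benzyloxy)phenyl]-5,7-dimethoxychroman | COc1cc(OC)c2c(c1)O[C@H](c1ccc(OCc3ccccc3)cc1)C[C@H]2c1c(O[C@@H](CC=C)c2ccccc2)cc(OCc2ccccc2)cc1OCc1ccccc1
F6 | step 8 | (3S)-3-(3,5-bis(benzyloxy)-2-{(2S,4R)-2-[4-(benzyloxy)phenyl]-5,7-dimethoxychroman-4-yl}phenoxy)-3-phenylpropanal | COc1cc(OC)c2c(c1)O[C@H](c1ccc(OCc3ccccc3)cc1)C[C@H]2c1c(O[C@@H](CC=O)c2ccccc2)cc(OCc2ccccc2)cc1OCc1ccccc1
F7 | step 6 | (3R)-3-[2-(allyloxy)-4,6-bis(benzyloxy)phenyl]-1-[4-(benzyloxy)phenyl]-3-(2-hydroxy-4,6-dimethoxyphenyl)propan-1-one | O=C(C[C@H](c1c(O)cc(OC)cc1OC)c1c(OCC=C)cc(OCc2ccccc2)cc1OCc1ccccc1)c1ccc(OCc2ccccc2)cc1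
F8 | step 6 | (1R,3R)-3-[2-(allyloxy)-4,6-bis(benzyloxy)phenyl]-1-[4-(benzyloxy)phenyl]-3-(2-hydroxy-4,6-dimethoxyphenyl)propan-1-ol | O[C@H](C[C@H](c1c(O)cc(OC)cc1OC)c1c(OCC=C)cc(OCc2ccccc2)cc1OCc1ccccc1)c1ccc(OCc2ccccc2)cc1
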